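## The problem

The target, 2-[3-chloro-4-hydroxy-2-methoxy-6-(methoxycarbonyl)phenoxy]-6-hydroxy-4-methylbenzoic acid (13), is an achiral diaryl ether. There is no stereochemistry to control; the difficulty lies in regiochemistry and in telling like functional groups apart. The ether oxygen lies between two ortho substituents on ring A (methyl ester and methoxy group) and next to the carboxyl group on ring B, so a direct aryl–oxygen coupling would have to join a 2,6-disubstituted phenol to an ortho-substituted aryl partner. Ring A is pentasubstituted, and its chlorine must sit between the methoxy and the hydroxy group, a position that late chlorination of an activated ring would not reach reliably. A methyl ester on ring A stands beside a free carboxylic acid on ring B, which excludes any late saponification. The two phenols must be unmasked without loss of the methyl ether, the aryl chloride is at risk under hydrogenolysis, and the 2,6-dioxygenated benzoic acid of ring B decarboxylates easily in hot acid. The enabling feature is the pattern of ring B: C1 with its carboxyl, C6 with its hydroxyl and C5 form a 3-oxobutanoate unit, while the methyl group, C4, C3 and C2 form an acetyl–CH=C(O) unit whose C2 is at the oxidation level of an acid derivative. The ether oxygen can therefore be attached to C2 while that carbon is still an electrophilic vinyl carbon, and ring B can be grown around it afterwards.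

## Retrosynthesis

**13 from 12.** The two oxygen–benzyl bonds of 12 are cut, the phenol ether on ring A and the ester on ring B. A benzyl ester marks the ring B carboxyl as different from the ring A methyl ester from the moment it is introduced. Both benzyl groups can fall in one Lewis-acid operation that needs neither base nor hydrogen, so the methyl ester and the chlorine are not endangered. The forward step must cleave a benzyl ether and a chelated benzyl ester while sparing a non-chelated methyl ether.

**12 from 8 and 9.** Two bonds of ring B are cut, C4–C5 and C1–C2, which divides the ring into the chloroenone 8 and benzyl acetoacetate 9, used as its dianion 10; the open-chain adduct 11 is not isolated. The neighbouring cut, the aryl–oxygen bond itself, would demand a coupling at a doubly ortho-substituted phenol. The same [3+3] dissection run in the opposite order (a silyl dienol ether attacking the β-carbon of the enone first under Lewis acid) would place the aryloxy group para to the ester. The chosen order fixes the regiochemistry, because the terminal carbanion takes the ketone and only the central carbon is left for the chloro(aryloxy) carbon. The precursors are far simpler: a four-carbon enone hung on the ring A oxygen and a commodity keto ester. The forward reaction must give carbonyl addition in preference to conjugate attack, leave the ring A methyl ester alone, close through carbon and not through oxygen, and expel chloride and not aryloxide.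

**8 from 6 and 7.** The vinyl carbon–oxygen bond is cut, giving the phenol 6 and 4,4-dichlorobut-3-en-2-one (7). This moves the hindered C–O bond formation to an addition–elimination at a strongly electrophilic, unhindered vinyl carbon. The forward reaction must stop after one of the two chlorines has been replaced.

**6 from 5.** The benzyl–oxygen bond is cut. The hydroquinone 5 has one hydroxyl locked in a hydrogen bond to the ester and one free hydroxyl next to chlorine. Selective alkylation of the free one removes the need for a protecting-group pair on the other.

**5 from 3.** The new phenolic C–O bond is traced back to the C–CHO bond of 3 by an aryl migration to oxygen through the formate 4. The para-hydroxyl of 3 is what makes this oxidation easy. The ester is placed before the oxidation so that it can differentiate the two hydroxyls of 5.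

**3 from 2 from 1.** The ester carbon–carbon bond of 3 is cut back to the C–Br bond of 2, and that bond to a C–H bond of 2-chlorovanillin (1). Compound 1 already holds chlorine between the methoxy carbon and the carbon that will become oxygenated. Its hydroxyl directs bromination to the only free ortho position, which is the carbon that must carry the ester. The forward reactions must brominate regioselectively and carbonylate at C–Br without touching C–Cl.

## Roads not taken

**Alternative 1:** Ring B stays aromatic and two bonds to it are cut, the C2–O ether bond and the C1–carboxyl bond.
- Forward key step: CsF would release the aryne A3, which is 3-(benzyloxy)-5-methylbenzyne, from the silyl triflate A2. The cesium salt of the ring A bromophenol A1 would add to A3 at the aryne carbon remote from the benzyloxy group, and the aryl anion left next to that group would be carboxylated by carbon dioxide A4 to give the acid A5.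
- Merits: the plan is convergent and forms the hindered ether without a metal catalyst. The carboxyl arrives free and already distinct from the ring A ester. The sense of addition to 3-alkoxyarynes of the type of A3 is dependable.
- Weak points: the 2,6-disubstituted phenoxide is partly tied up by A4 as a carbonate. The aryl anion must be carboxylated faster than it is protonated. Ring A cannot carry its ester in this step, since the aryl anion would close onto it to a xanthone, so bromine stands in and must later be carbonylated beside a free acid before the benzyl groups are removed. A2 needs several steps of its own, and A1 needs a protect–oxidize–benzylate–deprotect sequence from 2.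
- Comparison: this road is more convergent than the chosen plan, and its key step lies closer to documented aryne insertion chemistry. The chosen plan sets against it a markedly shorter sequence (seven steps in one line), no silyl triflate synthesis, no late carbonylation next to a free acid, and ring B made from two cheap four-carbon pieces.

**Alternative 2:** Ring A is cut instead of ring B, at the two bonds that meet at its ester-bearing carbon (C1–C2 and C1–C6, C6 being the ether carbon).
- Forward key step: the methyl ketone enolate of the aryloxymethyl chloro(methoxy) enone A6 would be acylated by dimethyl oxalate A7. The aryloxymethyl carbon would then condense with the new keto group and close ring A, which aromatizes by dehydration and enolization to A8.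
- Merits: the ether bond comes from a plain O-alkylation at a primary carbon, the most reliable C–O bond formation in any of the four plans. No vinylogous acid chloride is handled. A7 is a commodity reagent that delivers ring carbon C1 together with its methyl ester. The tert-butyl ester and MOM (methoxymethyl) ether keep ring B orthogonal.
- Weak points: the acyclic tetrasubstituted enone A6 must be made with Z geometry and with chlorine and methoxy in fixed positions, which costs several steps. After acylation by A7 the chain is a stabilized enolate, so the closure needs a second deprotonation at the aryloxymethyl carbon and an attack on the very carbonyl that this enolate deactivates. Closure through oxygen to a pyranone competes.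
- Comparison: this road is better than the chosen plan in how the ether is made. It is weaker in that it builds the more substituted ring from scratch, whereas the chosen plan buys the chloro/methoxy/oxygen pattern of ring A in 1 and builds the simple ring.

**Alternative 3:** Ring B is again the ring that is built, but it is cut into a four-carbon and a two-carbon piece (C2–C3 and C1–C6 bonds).
- Forward key step: the vinylketene acetal A9 would add to the aryloxypropiolate A10 in a Diels–Alder reaction, the methylene end of the diene bonding to the aryloxy-bearing alkyne carbon. Loss of the methoxy and silyl groups from the adduct would give the salicylate A11.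
- Merits: cycloaddition of vinylketene acetals to alkynoates is an established salicylate synthesis. It runs under neutral, thermal conditions, so the ring A methyl ester meets neither a dianion nor a strong Lewis acid. The push–pull polarization of A10 matches the diene.
- Weak points: A10 is an aryl ynol ether with an ester and must be made from the same hindered phenol 6 in two or three uncertain steps. It is a sluggish dienophile, so the heating needed invites silyl transfer and open-chain Michael adducts from A9.
- Comparison: in precedent for the ring-forming event and in mildness this road is better than the chosen plan. The chosen plan sets against it a one-step access to its electrophile 8 from 6 and 7, and a ring closure driven by a strongly electrophilic cation and not by a reluctant cycloaddition. Both plans depend equally on attaching 6 to an electron-poor unsaturated carbon.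

Key step: step 6

Remark on the chemistry (assumption): compounds 1, 7 and 9 are taken to be purchasable, and 8 is drawn as its Z isomer although either double-bond isomer would converge on 12 in step 6.

## Route

Step 1
Reactants: 1 2-chloro-4-hydroxy-3-methoxybenzaldehyde (2-chlorovanillin)
Product: 2 5-bromo-2-chloro-4-hydroxy-3-methoxybenzaldehyde
Conditions: Br2, NaOAc, AcOH, rt
Reagents that add atoms: bromine, BrBr
Why: Electrophilic aromatic bromination; the hydroxyl directs to its only free ortho position (C5), which is also meta to the aldehyde, while C6 is deactivated by the ortho aldehyde.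

Step 2
Reactants: 2 5-bromo-2-chloro-4-hydroxy-3-methoxybenzaldehyde
Product: 3 methyl 4-chloro-5-formyl-2-hydroxy-3-methoxybenzoate
Conditions: Pd(OAc)2 (cat.), Xantphos (cat.), Et3N, MeOH, CO (1 atm), 70 °C
Reagents that add atoms: carbon monoxide, [C-]#[O+]; methanol, CO
Why: Palladium-catalysed methoxycarbonylation of an aryl bromide; zerovalent palladium inserts into C–Br far faster than into C–Cl, CO inserts and methanol cleaves the acyl palladium species, and the aldehyde and free phenol are tolerated.

Step 3
Reactants: 3 methyl 4-chloro-5-formyl-2-hydroxy-3-methoxybenzoate
Product: 5 methyl 4-chloro-2,5-dihydroxy-3-methoxybenzoate, via aryl formate 4 (not isolated)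
Conditions: Na2CO3·1.5H2O2 (sodium percarbonate), THF/H2O, 0 °C to rt, N2; then aq Na2S2O3, dil. HCl
Reagents that add atoms: hydrogen peroxide (delivered by sodium percarbonate), OO
Why: Dakin oxidation; hydroperoxide adds to the aldehyde of the para-phenoxide, the aryl group migrates to oxygen and the formate 4 is hydrolysed in the carbonate medium. The cold, buffered conditions and the low electrophilicity of an ester next to a phenoxide should spare the methyl ester.

Step 4
Reactants: 5 methyl 4-chloro-2,5-dihydroxy-3-methoxybenzoate
Product: 6 methyl 5-(benzyloxy)-4-chloro-2-hydroxy-3-methoxybenzoate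
Conditions: BnBr (1 equiv), K2CO3, acetone, reflux, N2
Reagents that add atoms: benzyl bromide, BrCc1ccccc1
Why: Regioselective Williamson ether synthesis; the 2-hydroxyl is hydrogen-bonded to the ester carbonyl and flanked on both sides, so the free and more acidic 5-hydroxyl next to chlorine is alkylated, as is usual for 2,5-dihydroxybenzoates.

Step 5
Reactants: 6 methyl 5-(benzyloxy)-4-chloro-2-hydroxy-3-methoxybenzoate, 7 4,4-dichlorobut-3-en-2-one
Product: 8 methyl 5-(benzyloxy)-4-chloro-2-{[(1Z)-1-chloro-3-oxobut-1-en-1-yl]oxy}-3-methoxybenzoate
Conditions: K2CO3, 7 (slight excess), MeCN, 0 °C to rt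
Reagents that add atoms: none
Why: Nucleophilic vinylic substitution by addition–elimination; the phenoxide adds to the β-carbon of the β,β-dichlorovinyl ketone and the enolate expels chloride. The product is a donor-substituted enone, much less electrophilic than 7, and the phenoxide is hindered, so a second displacement should be slow. The Z isomer, with the bulky aryloxy group trans to the acetyl group, is expected to prevail.

Step 6
Reactants: 8 methyl 5-(benzyloxy)-4-chloro-2-{[(1Z)-1-chloro-3-oxobut-1-en-1-yl]oxy}-3-methoxybenzoate, 9 benzyl 3-oxobutanoate (benzyl acetoacetate)
Product: 12 benzyl 2-[4-(benzyloxy)-3-chloro-2-methoxy-6-(methoxycarbonyl)phenoxy]-6-hydroxy-4-methylbenzoate, via acetoacetate dianion 10 (not isolated), via tertiary allylic alcohol 11 (not isolated)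
Conditions: 9, NaH then nBuLi, THF, 0 °C; 8, THF, −78 °C; AcOH, −78 °C, cold extractive work-up; crude 11, BF3·OEt2, 4 Å MS, CH2Cl2, −78 to 0 °C
Reagents that add atoms: none
Why: Proposed new method: at −78 °C the hard terminal carbon of dianion 10 should add to the ketone carbonyl of 8 (1,2-addition) to give, after protonation, the racemic tertiary allylic alcohol 11, whose stereocenter disappears on aromatization. BF3·OEt2 then ionizes the tertiary hydroxyl to an allyl cation that is delocalized onto the chloro(aryloxy) carbon and stabilized there by the aryloxy lone pair. The enol of the β-keto ester attacks this carbon through its central carbon and closes ring B in a six-membered, 6-endo-trig sense with respect to the allyl cation; chloride then leaves, and loss of a proton and tautomerization of the ring ketone give the phenol, so that water and HCl are lost overall. The closest known reaction types are the benzannulation of α-oxoketene dithioacetals (1,2-addition of a carbon nucleophile, then BF3-induced cycloaromatization) and the salicylate syntheses from β-keto ester dianions; neither has been shown for a β-chloro-β-aryloxy enone. No stereocenter is present in 12. The first selectivity needed is carbonyl addition over conjugate addition–elimination at the chloro(aryloxy) carbon, which would end in the 4-aryloxy-6-methyl isomer; it should be secured by the hard, lithium-bound carbanion at low temperature and by the donor aryloxy group, which lowers the electrophilicity of the β-carbon. The second is loss of chloride and not of aryloxide from the ring-closed intermediate, secured by the much better leaving-group ability of chloride. Closure through the ketone oxygen to a pyran is reversible through the same cation, whereas closure through carbon is made irreversible by aromatization.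

Step 7
Reactants: 12 benzyl 2-[4-(benzyloxy)-3-chloro-2-methoxy-6-(methoxycarbonyl)phenoxy]-6-hydroxy-4-methylbenzoate
Product: 13 2-[3-chloro-4-hydroxy-2-methoxy-6-(methoxycarbonyl)phenoxy]-6-hydroxy-4-methylbenzoic acid
Conditions: BCl3, C6HMe5 (pentamethylbenzene), CH2Cl2, −78 to 0 °C; then MeOH/H2O
Reagents that add atoms: none
Why: Lewis-acid debenzylation with a non-basic cation scavenger; BCl3 activates the aryl benzyl ether and the boron-chelated salicylate benzyl ester, and the benzyl cations are taken up by pentamethylbenzene in a Friedel–Crafts alkylation. At low temperature the methyl ester, the non-chelated methyl ether and the aryl chloride should remain.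

## Compound list

1 | 2-chloro-4-hydroxy-3-methoxybenzaldehyde (2-chlorovanillin) | O=Cc1ccc(O)c(OC)c1Cl | starting material
2 | 5-bromo-2-chloro-4-hydroxy-3-methoxybenzaldehyde | O=Cc1cc(Br)c(O)c(OC)c1Cl | intermediate
3 | methyl 4-chloro-5-formyl-2-hydroxy-3-methoxybenzoate | COC(=O)c1cc(C=O)c(Cl)c(OC)c1O | intermediate
4 | methyl 4-chloro-5-(formyloxy)-2-hydroxy-3-methoxybenzoate | COC(=O)c1cc(OC=O)c(Cl)c(OC)c1O | intermediate (not isolated)
5 | methyl 4-chloro-2,5-dihydroxy-3-methoxybenzoate | COC(=O)c1cc(O)c(Cl)c(OC)c1O | intermediate
6 | methyl 5-(benzyloxy)-4-chloro-2-hydroxy-3-methoxybenzoate | COC(=O)c1cc(OCc2ccccc2)c(Cl)c(OC)c1O | intermediate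
7 | 4,4-dichlorobut-3-en-2-one | CC(=O)C=C(Cl)Cl | starting material
8 | methyl 5-(benzyloxy)-4-chloro-2-{[(1Z)-1-chloro-3-oxobut-1-en-1-yl]oxy}-3-methoxybenzoate | COC(=O)c1cc(OCc2ccccc2)c(Cl)c(OC)c1O/C(Cl)=C/C(C)=O | intermediate
9 | benzyl 3-oxobutanoate (benzyl acetoacetate) | CC(=O)CC(=O)OCc1ccccc1 | starting material
10 | lithium sodium 1-(benzyloxy)buta-1,3-diene-1,3-diolate (dianion of 9, enolate geometry not defined) | C=C([O-])C=C([O-])OCc1ccccc1.[Li+].[Na+] | intermediate (not isolated)
11 | benzyl (6Z)-7-[4-(benzyloxy)-3-chloro-2-methoxy-6-(methoxycarbonyl)phenoxy]-7-chloro-5-hydroxy-5-methyl-3-oxohept-6-enoate (racemic) | COC(=O)c1cc(OCc2ccccc2)c(Cl)c(OC)c1O/C(Cl)=C/C(C)(O)CC(=O)CC(=O)OCc1ccccc1 | intermediate (not isolated)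
12 | benzyl 2-[4-(benzyloxy)-3-chloro-2-methoxy-6-(methoxycarbonyl)phenoxy]-6-hydroxy-4-methylbenzoate | COC(=O)c1cc(OCc2ccccc2)c(Cl)c(OC)c1Oc1cc(C)cc(O)c1C(=O)OCc1ccccc1 | intermediate
13 | 2-[3-chloro-4-hydroxy-2-methoxy-6-(methoxycarbonyl)phenoxy]-6-hydroxy-4-methylbenzoic acid | COC(=O)c1cc(O)c(Cl)c(OC)c1Oc1cc(C)cc(O)c1C(=O)O | target

## Step count and risks

Total step count: 7. Longest linear sequence: 7 steps (1 to 13); 7 and 9 enter as purchased reagents.

**Step 6 (key step, proposed new method).**
- What may go wrong: conjugate addition–elimination at the chloro(aryloxy) carbon may compete with carbonyl addition, since a β-chloro enone is a vinylogous acid chloride. The dianion may enolize the methyl ketone. Alcohol 11 may undergo retro-aldol cleavage or hydrolytic 1,3-transposition to an aryl ester during work-up, because it is both an aldol and a masked acid derivative. The cation may close through the ketone oxygen.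
- Fallback (known chemistry), setting out from 6 and returning at 13: purchasable 2,6-difluoro-4-methylbenzaldehyde is treated with benzyl alcohol and NaH in THF, which displaces one fluoride and gives 2-(benzyloxy)-6-fluoro-4-methylbenzaldehyde F1. Nucleophilic aromatic substitution of the remaining aldehyde-activated fluoride by the phenoxide of 6 (Cs2CO3, DMSO, 100 °C) gives methyl 5-(benzyloxy)-2-[3-(benzyloxy)-2-formyl-5-methylphenoxy]-4-chloro-3-methoxybenzoate F2. Pinnick oxidation (NaClO2, NaH2PO4, 2-methylbut-2-ene, tBuOH/H2O) gives 2-(benzyloxy)-6-[4-(benzyloxy)-3-chloro-2-methoxy-6-(methoxycarbonyl)phenoxy]-4-methylbenzoic acid F3. BCl3 with pentamethylbenzene, as in step 7, then removes both benzyl ethers and gives 13.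

**Step 5.**
- What may go wrong: over-substitution, in which a second phenoxide displaces the remaining chloride, and hydrolysis of the moisture-sensitive chloroenone to an aryl acetoacetate during isolation.
- Fallback, setting out from 6 and returning at 12: two equivalents of 6 are driven onto 7 (Cs2CO3, DMF, 40 °C) to give the more water-stable ketene diaryl acetal 4,4-bis[4-(benzyloxy)-3-chloro-2-methoxy-6-(methoxycarbonyl)phenoxy]but-3-en-2-one F4. F4 is put through the conditions of step 6, in which one aryloxide leaves after ring closure in place of chloride. This gives 12 and returns one equivalent of 6 for reuse.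

**Step 3.**
- What may go wrong: saponification of the methyl ester in the basic peroxide medium, over-oxidation of the hydroquinone to a quinone, or hydride migration in place of aryl migration (giving the acid), since the ester withdraws electron density from the migrating ring.
- Fallback, setting out from 2 and returning at 6: the phenol of 2 is protected (MOMCl, iPr2NEt, CH2Cl2) as 5-bromo-2-chloro-3-methoxy-4-(methoxymethoxy)benzaldehyde F5. Baeyer–Villiger oxidation with mCPBA gives 5-bromo-2-chloro-3-methoxy-4-(methoxymethoxy)phenyl formate F6, which is cleaved without isolation (K2CO3, MeOH) to 5-bromo-2-chloro-3-methoxy-4-(methoxymethoxy)phenol F7. Benzylation (BnBr, K2CO3, DMF) gives 1-(benzyloxy)-5-bromo-2-chloro-3-methoxy-4-(methoxymethoxy)benzene F8. Methoxycarbonylation under the conditions of step 2 gives methyl 5-(benzyloxy)-4-chloro-3-methoxy-2-(methoxymethoxy)benzoate F9, and HCl in MeOH removes the acetal to give 6.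

**Step 7.**
- What may go wrong: incomplete cleavage of the benzyl ester, loss of the ring A methyl ether on warming, or acid-induced decarboxylation of the electron-rich salicylic acid.
- Fallback, setting out from 12 and returning at 13 with no new compound: neutral catalytic hydrogenolysis (H2 at 1 atm, Pd/C, EtOAc, rt), stopped as soon as both benzyl groups are gone. Hydrogenolysis of the benzyl ester and ether is much faster than reduction of the aryl chloride in the absence of base.

## Further compounds

F1 | step 6 | 2-(benzyloxy)-6-fluoro-4-methylbenzaldehyde | O=Cc1c(F)cc(C)cc1OCc1ccccc1
F2 | step 6 | methyl 5-(benzyloxy)-2-[3-(benzyloxy)-2-formyl-5-methylphenoxy]-4-chloro-3-methoxybenzoate | COC(=O)c1cc(OCc2ccccc2)c(Cl)c(OC)c1Oc1cc(C)cc(OCc2ccccc2)c1C=O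
F3 | step 6 | 2-(benzyloxy)-6-[4-(benzyloxy)-3-chloro-2-methoxy-6-(methoxycarbonyl)phenoxy]-4-methylbenzoic acid | COC(=O)c1cc(OCc2ccccc2)c(Cl)c(OC)c1Oc1cc(C)cc(OCc2ccccc2)c1C(=O)O
F4 | step 5 | 4,4-bis[4-(benzyloxy)-3-chloro-2-methoxy-6-(methoxycarbonyl)phenoxy]but-3-en-2-one | CC(=O)C=C(Oc1c(OC)c(Cl)c(OCc2ccccc2)cc1C(=O)OC)Oc1c(OC)c(Cl)c(OCc2ccccc2)cc1C(=O)OC
F5 | step 3 | 5-bromo-2-chloro-3-methoxy-4-(methoxymethoxy)benzaldehyde | O=Cc1cc(Br)c(OCOC)c(OC)c1Cl
F6 | step 3 | 5-bromo-2-chloro-3-methoxy-4-(methoxymethoxy)phenyl formate | O=COc1cc(Br)c(OCOC)c(OC)c1Cl
F7 | step 3 | 5-bromo-2-chloro-3-methoxy-4-(methoxymethoxy)phenol | Oc1cc(Br)c(OCOC)c(OC)c1Cl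
F8 | step 3 | 1-(benzyloxy)-5-bromo-2-chloro-3-methoxy-4-(methoxymethoxy)benzene | COCOc1c(Br)cc(OCc2ccccc2)c(Cl)c1OC
F9 | step 3 | methyl 5-(benzyloxy)-4-chloro-3-methoxy-2-(methoxymethoxy)benzoate | COC(=O)c1cc(OCc2ccccc2)c(Cl)c(OC)c1OCOC
F0 | step 7 | none | none
A1 | alternative 1 | 4-(benzyloxy)-6-bromo-3-chloro-2-methoxyphenol | Oc1c(Br)cc(OCc2ccccc2)c(Cl)c1OC
A2 | alternative 1 | 3-(benzyloxy)-5-methyl-2-(trimethylsilyl)phenyl trifluoromethanesulfonate | Cc1cc(OCc2ccccc2)c([Si](C)(C)C)c(OS(=O)(=O)C(F)(F)F)c1
A3 | alternative 1 | 3-(benzyloxy)-5-methylbenzyne (3-(benzyloxy)-5-methyl-1,2-didehydrobenzene) | CC1=CC#CC(OCc2ccccc2)=C1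
A4 | alternative 1 | carbon dioxide | O=C=O
A5 | alternative 1 | 2-(benzyloxy)-6-[4-(benzyloxy)-6-bromo-3-chloro-2-methoxyphenoxy]-4-methylbenzoic acid | OC(=O)c1c(OCc2ccccc2)cc(C)cc1Oc1c(Br)cc(OCc2ccccc2)c(Cl)c1OC
A6 | alternative 2 | tert-butyl 2-{[(2Z)-3-chloro-2-methoxy-4-oxopent-2-en-1-yl]oxy}-6-(methoxymethoxy)-4-methylbenzoate | CC(=O)/C(Cl)=C(/OC)COc1cc(C)cc(OCOC)c1C(=O)OC(C)(C)C
A7 | alternative 2 | dimethyl oxalate | COC(=O)C(=O)OC
A8 | alternative 2 | tert-butyl 2-[3-chloro-4-hydroxy-2-methoxy-6-(methoxycarbonyl)phenoxy]-6-(methoxymethoxy)-4-methylbenzoate | COC(=O)c1cc(O)c(Cl)c(OC)c1Oc1cc(C)cc(OCOC)c1C(=O)OC(C)(C)C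
A9 | alternative 3 | 1-methoxy-3-methyl-1-(trimethylsilyloxy)buta-1,3-diene (ketene acetal geometry not defined) | COC(O[Si](C)(C)C)=CC(C)=C
A10 | alternative 3 | tert-butyl 3-[4-(benzyloxy)-3-chloro-2-methoxy-6-(methoxycarbonyl)phenoxy]prop-2-ynoate | COC(=O)c1cc(OCc2ccccc2)c(Cl)c(OC)c1OC#CC(=O)OC(C)(C)C
A11 | alternative 3 | tert-butyl 2-[4-(benzyloxy)-3-chloro-2-methoxy-6-(methoxycarbonyl)phenoxy]-6-hydroxy-4-methylbenzoate | COC(=O)c1cc(OCc2ccccc2)c(Cl)c(OC)c1Oc1cc(C)cc(O)c1C(=O)OC(C)(C)C
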